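**Retrosynthetic overview**
1. Feature: in ring C, ring B is bonded to C3 and C2 carries only H. This is a C6–C3–C6 chain whose aryl group has moved from Cβ to Cα. The 2'- and 4'-OMe groups lie ortho and para to C1', so ring B is a very good migrating group.
2. Last disconnection, C6–CH2 of the prenyl chain: [3,3] shift of the 7-O-(1,1-dimethylallyl) ether of isocaviunin. C8 is blocked by OMe, so only C6 can keep the chain, and the alkene enters after all oxidations.
3. Key disconnection, C3–C1' and O1–C2: a 2'-hydroxychalcone undergoes an aryl shift with Tl(NO3)3, followed by acid closure. Ring C is the only ring formed. Rings A and B are bought.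
4. Cα=Cβ: Claisen–Schmidt union of 4-(benzyloxy)-2-hydroxy-3,6-dimethoxyacetophenone with 2,4,5-trimethoxybenzaldehyde.
5. Ring A pattern: phloroacetophenone is dibenzylated, para-hydroxylated (Elbs) and dimethylated, and the benzyl groups are then reset. Benzyl is used instead of an acetal because the Elbs sulfate must be hydrolysed in hot acid.

Key step: step 7

Remark: the target has no stereocentre, and its only side-chain alkene is trisubstituted with two identical methyl ends. The rearranged acetal and the Claisen dienone are racemic transients whose stereocentres disappear.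

**Step 1**
Reactants: 1 2',4',6'-trihydroxyacetophenone (phloroacetophenone, dried)
Product: 2 1-[2,4-bis(benzyloxy)-6-hydroxyphenyl]ethanone
Conditions: BnBr (2.1 equiv), K2CO3 (2.2 equiv), DMF, rt to 50 °C
Reagents that add atoms: benzyl bromide, BrCc1ccccc1
Why: Williamson etherification in which the 4-OH and one of the two equivalent ortho OH groups react while the last OH is held by its hydrogen bond to the acetyl oxygen; benzyl is chosen because it should outlast both the alkaline persulfate and the hot aqueous acid of step 2, which an acetal protecting group would not.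

**Step 2**
Reactants: 2 1-[2,4-bis(benzyloxy)-6-hydroxyphenyl]ethanone
Product: 4 1-[2,4-bis(benzyloxy)-3,6-dihydroxyphenyl]ethanone, via potassium aryl sulfate 3 (not isolated)
Conditions: K2S2O8 (1.1 equiv), aq KOH, pyridine, 10–20 °C, 24 h; acidify to pH 4 and wash out unchanged 2 (Et2O); then 2 M HCl, 75 °C, N2
Reagents that add atoms: potassium peroxydisulfate, [K+].[K+].[O-]S(=O)(=O)OOS(=O)(=O)[O-]
Why: Elbs persulfate oxidation, in which the phenoxide of 2 attacks a peroxide oxygen of peroxydisulfate through the carbon para to O− (the CH between the two benzyloxy groups), and acid hydrolysis of aryl sulfate 3 by S–O cleavage should free the hydroquinone with the benzyl ethers intact.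

**Step 3**
Reactants: 4 1-[2,4-bis(benzyloxy)-3,6-dihydroxyphenyl]ethanone
Product: 5 1-[2,4-bis(benzyloxy)-3,6-dimethoxyphenyl]ethanone
Conditions: MeI (excess), K2CO3, DMF, 40 °C, N2
Reagents that add atoms: iodomethane, CI
Why: Exhaustive Williamson O-methylation, in which the polar solvent and excess MeI overcome the hydrogen bond of the ortho hydroxyl, so that the former phenol becomes the future 5-OMe and the new oxygen the future 8-OMe.

**Step 4**
Reactants: 5 1-[2,4-bis(benzyloxy)-3,6-dimethoxyphenyl]ethanone
Product: 6 1-(2,4-dihydroxy-3,6-dimethoxyphenyl)ethanone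
Conditions: H2 (1 atm), 10% Pd/C, EtOAc–MeOH, rt
Reagents that add atoms: none
Why: Catalytic hydrogenolysis of both aryl benzyl ethers, under which the di-ortho-substituted aryl ketone and the methyl ethers are inert at 1 atm and room temperature.

**Step 5**
Reactants: 6 1-(2,4-dihydroxy-3,6-dimethoxyphenyl)ethanone
Product: 7 1-[4-(benzyloxy)-2-hydroxy-3,6-dimethoxyphenyl]ethanone
Conditions: BnBr (1.05 equiv), K2CO3 (1.1 equiv), acetone, reflux
Reagents that add atoms: benzyl bromide, BrCc1ccccc1
Why: Regioselective Williamson benzylation, since the 4-OH para to the acetyl group is the more acidic and is free whereas the 2-OH is hydrogen-bonded to C=O and flanked by OMe, so one equivalent of BnBr should cap O4 only.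

**Step 6**
Reactants: 7 1-[4-(benzyloxy)-2-hydroxy-3,6-dimethoxyphenyl]ethanone; 8 2,4,5-trimethoxybenzaldehyde
Product: 9 (E)-1-[4-(benzyloxy)-2-hydroxy-3,6-dimethoxyphenyl]-3-(2,4,5-trimethoxyphenyl)prop-2-en-1-one
Conditions: KOH (50% aq, excess), EtOH, rt, 48–72 h; then cold dilute HCl
Reagents that add atoms: none
Why: Claisen–Schmidt condensation (aldol addition, then E1cB loss of water) between the methyl ketone enolate and a non-enolisable aldehyde, which gives the conjugated E-enone under thermodynamic control, and in strong base the product stays as the open chalcone phenoxide instead of closing to a flavanone.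

**Step 7**
Reactants: 9 (E)-1-[4-(benzyloxy)-2-hydroxy-3,6-dimethoxyphenyl]-3-(2,4,5-trimethoxyphenyl)prop-2-en-1-one
Product: 11 7-(benzyloxy)-5,8-dimethoxy-3-(2,4,5-trimethoxyphenyl)-4H-chromen-4-one, via rearranged dimethyl acetal 10 (not isolated)
Conditions: Tl(NO3)3·3H2O (1.05 equiv), MeOH–HC(OMe)3, rt, 2–4 h; then 2 M aq HCl, 55 °C, same flask; filter off TlCl
Reagents that add atoms: methanol, CO (supplies the two methoxy groups of acetal 10; both leave again on ring closure, so 11 holds no reagent atom)
Why: This is the known oxidative 1,2-aryl migration of 2'-hydroxychalcones by trivalent thallium nitrate, followed by acid cyclisation to the isoflavone. Tl(NO3)3 adds across Cα=Cβ with methanol entering at the benzylic Cβ; heterolysis of the weak Cα–Tl bond, which releases monovalent thallium, is assisted by ring B, which bridges as a phenonium ion and ends on Cα (new C3–C1' bond), and the oxocarbenium ion left at Cβ takes up a second methanol to give racemic acetal 10. Aqueous HCl ionises the acetal, the 2'-OH adds to the C=O+ carbon in a 6-exo-trig closure (new O1–C2 bond, ring C), and loss of methanol gives the aromatic pyranone, which erases the single stereocentre of 10, so no stereocontrol is needed. Aryl migration has to beat aroyl migration and aurone formation, and it should, because the methoxy groups ortho and para to C1 of ring B stabilise the phenonium ion while the acyl group migrates poorly. Closure can use only the oxygen beside the future 8-OMe because the other ortho oxygen is a methyl ether, and the enone is the only alkene present because the prenyl group is added later. One equivalent of oxidant and HC(OMe)3 as water scavenger should keep the chelated phenol and the electron-rich rings from over-oxidation.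

**Step 8**
Reactants: 11 7-(benzyloxy)-5,8-dimethoxy-3-(2,4,5-trimethoxyphenyl)-4H-chromen-4-one
Product: 12 7-hydroxy-5,8-dimethoxy-3-(2,4,5-trimethoxyphenyl)-4H-chromen-4-one
Conditions: H2 (1 atm), 10% Pd/C, EtOAc–MeOH, rt, stopped after one equivalent
Reagents that add atoms: none
Why: Hydrogenolysis of the aryl benzyl ether, which is much faster than reduction of the conjugated, trisubstituted C2=C3 bond of the chromone when the uptake is limited.

**Step 9**
Reactants: 12 7-hydroxy-5,8-dimethoxy-3-(2,4,5-trimethoxyphenyl)-4H-chromen-4-one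
Product: 13 5,7-dihydroxy-8-methoxy-3-(2,4,5-trimethoxyphenyl)-4H-chromen-4-one (isocaviunin)
Conditions: BCl3 (1 M in CH2Cl2, 2.5 equiv), CH2Cl2, −78 to 0 °C; then H2O–MeOH
Reagents that add atoms: none
Why: Chelation-directed Lewis acid ether cleavage, in which BCl3 binds the C4 carbonyl oxygen and the peri 5-OMe in a six-membered chelate and chloride removes that methyl group alone, while the 8-, 2'-, 4'- and 5'-OMe groups cannot form such a chelate and should persist at low temperature.

**Step 10**
Reactants: 13 isocaviunin; 14 3-chloro-3-methylbut-1-yne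
Product: 15 5-hydroxy-8-methoxy-7-[(2-methylbut-3-yn-2-yl)oxy]-3-(2,4,5-trimethoxyphenyl)-4H-chromen-4-one
Conditions: 14 (3 equiv), K2CO3, KI (cat.), CuI (cat.), acetone, reflux
Reagents that add atoms: none
Why: Copper-assisted propargylic O-alkylation of Williamson type, which runs through an allenylidene or ion-pair intermediate and so allows substitution at the tertiary carbon; the acidic 7-OH reacts and the 5-OH, hydrogen-bonded to C4=O, does not.

**Step 11**
Reactants: 15 5-hydroxy-8-methoxy-7-[(2-methylbut-3-yn-2-yl)oxy]-3-(2,4,5-trimethoxyphenyl)-4H-chromen-4-one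
Product: 16 5-hydroxy-8-methoxy-7-[(2-methylbut-3-en-2-yl)oxy]-3-(2,4,5-trimethoxyphenyl)-4H-chromen-4-one
Conditions: H2 (1 atm), 5% Pd/CaCO3 poisoned with Pb(OAc)2, quinoline, EtOAc, rt, stopped after one equivalent
Reagents that add atoms: none
Why: Semihydrogenation of Lindlar type, in which the terminal alkyne binds the lead- and quinoline-poisoned palladium surface far better than the vinyl product or the chromone C2=C3 bond, so uptake should stop at the 1,1-dimethylallyl ether.

**Step 12**
Reactants: 16 5-hydroxy-8-methoxy-7-[(2-methylbut-3-en-2-yl)oxy]-3-(2,4,5-trimethoxyphenyl)-4H-chromen-4-one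
Product: 18 5,7-dihydroxy-8-methoxy-6-(3-methylbut-2-en-1-yl)-3-(2,4,5-trimethoxyphenyl)-4H-chromen-4-one (6-prenylisocaviunin), via C6-prenyl cyclohexadienone 17 (not isolated)
Conditions: PhNEt2, 130 °C, Ar
Reagents that add atoms: none
Why: Aromatic Claisen rearrangement, in which the [3,3] shift through a six-membered transition state inverts the allyl unit so that the tertiary ether delivers a linear prenyl group to C6 and dienone 17 tautomerises to the phenol, whereas a shift to the other ortho carbon C8 cannot rearomatise because of its OMe group and reverts.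

**Compound list**
1 | 2',4',6'-trihydroxyacetophenone | CC(=O)c1c(O)cc(O)cc1O | starting material
2 | 1-[2,4-bis(benzyloxy)-6-hydroxyphenyl]ethanone | CC(=O)c1c(O)cc(OCc2ccccc2)cc1OCc1ccccc1 | intermediate
3 | potassium 3-acetyl-2,6-bis(benzyloxy)-4-hydroxyphenyl sulfate (not isolated) | CC(=O)c1c(O)cc(OCc2ccccc2)c(OS(=O)(=O)[O-])c1OCc1ccccc1.[K+] | intermediate
4 | 1-[2,4-bis(benzyloxy)-3,6-dihydroxyphenyl]ethanone | CC(=O)c1c(O)cc(OCc2ccccc2)c(O)c1OCc1ccccc1 | intermediate
5 | 1-[2,4-bis(benzyloxy)-3,6-dimethoxyphenyl]ethanone | CC(=O)c1c(OC)cc(OCc2ccccc2)c(OC)c1OCc1ccccc1 | intermediate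
6 | 1-(2,4-dihydroxy-3,6-dimethoxyphenyl)ethanone | CC(=O)c1c(OC)cc(O)c(OC)c1O | intermediate
7 | 1-[4-(benzyloxy)-2-hydroxy-3,6-dimethoxyphenyl]ethanone | CC(=O)c1c(OC)cc(OCc2ccccc2)c(OC)c1O | intermediate
8 | 2,4,5-trimethoxybenzaldehyde | COc1cc(OC)c(C=O)cc1OC | starting material
9 | (E)-1-[4-(benzyloxy)-2-hydroxy-3,6-dimethoxyphenyl]-3-(2,4,5-trimethoxyphenyl)prop-2-en-1-one | COc1cc(OCc2ccccc2)c(OC)c(O)c1C(=O)/C=C/c1cc(OC)c(OC)cc1OC | intermediate
10 | 1-[4-(benzyloxy)-2-hydroxy-3,6-dimethoxyphenyl]-3,3-dimethoxy-2-(2,4,5-trimethoxyphenyl)propan-1-one (racemic, not isolated) | COC(OC)C(c1cc(OC)c(OC)cc1OC)C(=O)c1c(OC)cc(OCc2ccccc2)c(OC)c1O | intermediate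
11 | 7-(benzyloxy)-5,8-dimethoxy-3-(2,4,5-trimethoxyphenyl)-4H-chromen-4-one | O=c1c(-c3cc(OC)c(OC)cc3OC)coc2c(OC)c(OCc3ccccc3)cc(OC)c12 | intermediate
12 | 7-hydroxy-5,8-dimethoxy-3-(2,4,5-trimethoxyphenyl)-4H-chromen-4-one | O=c1c(-c3cc(OC)c(OC)cc3OC)coc2c(OC)c(O)cc(OC)c12 | intermediate
13 | 5,7-dihydroxy-8-methoxy-3-(2,4,5-trimethoxyphenyl)-4H-chromen-4-one (isocaviunin) | O=c1c(-c3cc(OC)c(OC)cc3OC)coc2c(OC)c(O)cc(O)c12 | intermediate
14 | 3-chloro-3-methylbut-1-yne | CC(C)(Cl)C#C | starting material
15 | 5-hydroxy-8-methoxy-7-[(2-methylbut-3-yn-2-yl)oxy]-3-(2,4,5-trimethoxyphenyl)-4H-chromen-4-one | O=c1c(-c3cc(OC)c(OC)cc3OC)coc2c(OC)c(OC(C)(C)C#C)cc(O)c12 | intermediate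
16 | 5-hydroxy-8-methoxy-7-[(2-methylbut-3-en-2-yl)oxy]-3-(2,4,5-trimethoxyphenyl)-4H-chromen-4-one | O=c1c(-c3cc(OC)c(OC)cc3OC)coc2c(OC)c(OC(C)(C)C=C)cc(O)c12 | intermediate
17 | 5-hydroxy-8-methoxy-6-(3-methylbut-2-en-1-yl)-3-(2,4,5-trimethoxyphenyl)-4H-chromene-4,7(6H)-dione (racemic, not isolated) | COC1=C2OC=C(c3cc(OC)c(OC)cc3OC)C(=O)C2=C(O)C(CC=C(C)C)C1=O | intermediate
18 | 6-prenylisocaviunin | COc1cc(OC)c(-c2coc3c(OC)c(O)c(CC=C(C)C)c(O)c3c2=O)cc1OC | target

**Total step count:** 12. **Longest linear sequence:** 12 steps (1 to 18); 8 and 14 are purchased.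

**Steps most likely to fail**

**Step 7.**
- What may go wrong: trivalent thallium may over-oxidise the tetra-oxygenated ring A phenol or the trimethoxyphenyl ring. The chalcone may close to a flavanone in the acid that is set free before oxidation occurs. The liberated nitric acid may nitrate the rings during the warm acid phase. Thallium salts are also very toxic and call for closed handling of all residues.
- Fallback: it sets out from 7 and comes back at 11.
 - Heating 7 with N,N-dimethylformamide dimethyl acetal should give the enaminone (E)-1-[4-(benzyloxy)-2-hydroxy-3,6-dimethoxyphenyl]-3-(dimethylamino)prop-2-en-1-one F1.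
 - I2 in CHCl3 should iodinate its α-carbon and trigger closure through the phenol, giving 7-(benzyloxy)-3-iodo-5,8-dimethoxy-4H-chromen-4-one F2.
 - Suzuki–Miyaura coupling of F2 with purchased (2,4,5-trimethoxyphenyl)boronic acid (Pd(PPh3)4, Na2CO3, DME–H2O, 80 °C) would form C3–C1' and deliver 11.
 - This path gives up the aryl shift and bypasses chalcone 9.

**Step 2.**
- What may go wrong: conversion may be low, the phenoxide may degrade oxidatively in alkaline persulfate, and the benzyl ether ortho to the acetyl group may be partly lost during the hot acid hydrolysis of the sulfate.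
- Fallback: it sets out from 1 and comes back at 7, replacing C–H oxidation by halogenation and C–O coupling.
 - One equivalent of BnBr with K2CO3 should give 1-[4-(benzyloxy)-2,6-dihydroxyphenyl]ethanone F3.
 - One equivalent of MeI with K2CO3 should give 1-[4-(benzyloxy)-2-hydroxy-6-methoxyphenyl]ethanone F4.
 - Electrophilic iodination ortho to the free phenol (I2, HIO3, aq EtOH) should give 1-[4-(benzyloxy)-2-hydroxy-3-iodo-6-methoxyphenyl]ethanone F5.
 - Ullmann-type methoxylation (NaOMe, CuBr, DMF–MeOH, 110 °C) would then install the 3-OMe group and give 7.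

**Step 10.**
- What may go wrong: substitution at the tertiary propargylic carbon by a weakly nucleophilic phenoxide flanked by the 8-OMe group may be slow. The chloride may eliminate to the enyne, and the ether may close early to a chromene.
- Fallback: it sets out from 13 and comes back at 18, using an easy primary alkylation and a cationic [1,3] shift in place of the [3,3] shift.
 - Prenyl bromide with K2CO3 in acetone should give 5-hydroxy-8-methoxy-7-[(3-methylbut-2-en-1-yl)oxy]-3-(2,4,5-trimethoxyphenyl)-4H-chromen-4-one F6.
 - Stirring F6 with montmorillonite K10 in CH2Cl2 should move the prenyl group, without inversion, to the only open ortho carbon C6 and give 18.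

**Further compounds**
F1 | step 7 | (E)-1-[4-(benzyloxy)-2-hydroxy-3,6-dimethoxyphenyl]-3-(dimethylamino)prop-2-en-1-one | CN(C)/C=C/C(=O)c1c(OC)cc(OCc2ccccc2)c(OC)c1O
F2 | step 7 | 7-(benzyloxy)-3-iodo-5,8-dimethoxy-4H-chromen-4-one | O=c1c(I)coc2c(OC)c(OCc3ccccc3)cc(OC)c12
F3 | step 2 | 1-[4-(benzyloxy)-2,6-dihydroxyphenyl]ethanone | CC(=O)c1c(O)cc(OCc2ccccc2)cc1O
F4 | step 2 | 1-[4-(benzyloxy)-2-hydroxy-6-methoxyphenyl]ethanone | CC(=O)c1c(OC)cc(OCc2ccccc2)cc1O
F5 | step 2 | 1-[4-(benzyloxy)-2-hydroxy-3-iodo-6-methoxyphenyl]ethanone | CC(=O)c1c(OC)cc(OCc2ccccc2)c(I)c1O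
F6 | step 10 | 5-hydroxy-8-methoxy-7-[(3-methylbut-2-en-1-yl)oxy]-3-(2,4,5-trimethoxyphenyl)-4H-chromen-4-one | O=c1c(-c3cc(OC)c(OC)cc3OC)coc2c(OC)c(OCC=C(C)C)cc(O)c12
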